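**Strategy.** The cyclohexene ring B, with C9=C9a conjugated to the lactone, is a Diels–Alder retron, and cyclohexane ring A is a bare (CH2)4 bridge from C8a to C4a. Both are cut back to a butenolide that carries a 3-(penta-1,4-dienyl) diene and a dienophile tethered through C3–C2'–C1', each ending in an allyl arm. In one flask, an intramolecular Diels–Alder reaction closes rings B and C and sets C3a, C4 and C4a, then ring-closing metathesis of the two allyl arms closes ring A last. The C8a hydroxyl sits at the only tertiary, allylic, vinylogously acidic C–H and is installed at the end by dienolate oxygenation. All stereochemistry descends from (S)-2-methylpiperidine.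

Key step: step 10

Remark on labels (himbacine-type locants, used in all names): C1 lactone carbonyl, O2, C3 (C–CH3), C3a, C4, C4a, C5–C8, C8a (C–OH), C9 (=CH), C9a; C1' is the CH2 on C4 and C2' the CH that carries the piperidine and is bonded to C3. Ring A = C4a–C5–C6–C7–C8–C8a; ring B = C3a–C4–C4a–C8a–C9–C9a; ring C = C3–C3a–C4–C1'–C2'; ring D = lactone.

Step 1
Reactants: 1 (S)-2-methylpiperidine
Product: 2 1-[(2S)-2-methylpiperidin-1-yl]ethan-1-one
Conditions: Ac2O, Et3N, CH2Cl2, 0 °C to rt
Reagents that add atoms: acetic anhydride CC(=O)OC(C)=O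
Why: N-acylation of the secondary amine installs the acetyl group that the target carries, so no nitrogen protecting group is needed, and the methyl-bearing stereocentre is not touched.

Step 2
Reactants: 2 1-[(2S)-2-methylpiperidin-1-yl]ethan-1-one
Product: 3 1-[(6S)-2-methoxy-6-methylpiperidin-1-yl]ethan-1-one (both C2 epimers)
Conditions: MeOH, Et4NOTs, graphite electrodes, undivided cell, constant current (ca. 2.5 F/mol), 10 °C
Reagents that add atoms: methanol CO
Why: Shono oxidation: the anodically formed amide radical cation loses a proton from the less substituted α-CH2 and methanol traps the N-acyliminium ion, so the aminal forms at the ring carbon remote from the methyl group and its configuration is irrelevant because step 5 ionises it again.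

Step 3
Reactants: 4 hexa-1,5-dien-3-ol (racemic), 5 2-methoxypropene
Product: 7 (5E)-nona-5,8-dien-2-one, via allyl isopropenyl ether 6 (not isolated)
Conditions: 5 (5 equiv), PPTS (cat.), sealed tube, 130 °C
Reagents that add atoms: none
Why: Saucy–Marbet (ketal Claisen) rearrangement: acid-catalysed exchange gives the allyl isopropenyl ether and its chair-like [3,3]-shift with the allyl substituent equatorial gives the E alkene, the carbinol stereocentre of 4 being destroyed.

Step 4
Reactants: 7 (5E)-nona-5,8-dien-2-one
Product: 8 trimethyl{[(2Z,5E)-nona-2,5,8-trien-2-yl]oxy}silane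
Conditions: TMSCl, Et3N, DMF, 100 °C (equilibrating)
Reagents that add atoms: chlorotrimethylsilane C[Si](C)(C)Cl
Why: Silyl enol ether formation under equilibrating conditions favours the more substituted internal Z enol ether, which makes C2' the nucleophilic carbon (the minor terminal isomer would give a linear, separable ketone in step 5).

Step 5
Reactants: 3 1-[(6S)-2-methoxy-6-methylpiperidin-1-yl]ethan-1-one, 8 trimethyl{[(2Z,5E)-nona-2,5,8-trien-2-yl]oxy}silane
Product: 10 (3R,5E)-3-[(2S,6S)-1-acetyl-6-methylpiperidin-2-yl]nona-5,8-dien-2-one, via N-acyliminium triflate 9 (not isolated)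
Conditions: TMSOTf (10 mol%), CH2Cl2, −78 °C
Reagents that add atoms: none
Why: Mukaiyama–Mannich reaction: the N-acyliminium ion holds its ring methyl pseudo-axial (A1,3 strain with N-acetyl) and is attacked axially through a chair-like transition state to give the 2,6-cis piperidine, while C2' is set in an open antiperiplanar transition state in which the CH2CH=CH arm lies over the iminium C–H side and away from the axial methyl (the C2' epimers are separable and the minor one can be re-equilibrated through the enol).

Step 6
Reactants: 10 (3R,5E)-3-[(2S,6S)-1-acetyl-6-methylpiperidin-2-yl]nona-5,8-dien-2-one, 11 ethyl propiolate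
Product: 13 ethyl (4S,5R,7E)-5-[(2S,6S)-1-acetyl-6-methylpiperidin-2-yl]-4-hydroxy-4-methylundeca-7,10-dien-2-ynoate, via lithium ethyl propiolate 12 (not isolated)
Conditions: 11, LiHMDS, THF, −78 °C; then 10, −78 °C; AcOH quench
Reagents that add atoms: none
Why: 1,2-Addition of a weakly basic lithium acetylide to the methyl ketone under Felkin–Anh control (attack anti to the bulky piperidinyl group and past H) sets the C3 carbinol so that the future lactone oxygen and the piperidine are cis on ring C.

Step 7
Reactants: 13 ethyl (4S,5R,7E)-5-[(2S,6S)-1-acetyl-6-methylpiperidin-2-yl]-4-hydroxy-4-methylundeca-7,10-dien-2-ynoate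
Product: 15 (5S)-5-[(1R,3E)-1-[(2S,6S)-1-acetyl-6-methylpiperidin-2-yl]hepta-3,6-dien-1-yl]-5-methyl-3-(tributylstannyl)furan-2(5H)-one, via hydroxy stannyl enoate 14 (not isolated)
Conditions: Bu3SnH, Pd(PPh3)4 (3 mol%), THF, 0 °C to rt; then PPTS (cat.), PhMe, 50 °C
Reagents that add atoms: tributyltin hydride CCCC[SnH](CCCC)CCCC
Why: Pd-catalysed syn-hydrostannation of the ynoate delivers hydride to the β-carbon and tin to the α-carbon (remote from the quaternary carbinol), so carbinol and ester are cis on the alkene and lactonise to the butenolide (ring D) with loss of ethanol; no stereocentre is formed.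

Step 8
Reactants: 16 pent-1-en-4-yne
Product: 18 (1E)-1-iodopenta-1,4-diene, via alkenylalane 17 (not isolated)
Conditions: DIBAL-H, hexane, 50 °C; then I2, THF, −50 °C to rt
Reagents that add atoms: iodine II
Why: Syn-hydroalumination of the terminal alkyne (faster than that of the monosubstituted alkene) and iodinolysis of the alkenyl–Al bond with retention give the E vinyl iodide.

Step 9
Reactants: 15 (5S)-5-[(1R,3E)-1-[(2S,6S)-1-acetyl-6-methylpiperidin-2-yl]hepta-3,6-dien-1-yl]-5-methyl-3-(tributylstannyl)furan-2(5H)-one, 18 (1E)-1-iodopenta-1,4-diene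
Product: 19 (5R)-5-[(1R,3E)-1-[(2S,6S)-1-acetyl-6-methylpiperidin-2-yl]hepta-3,6-dien-1-yl]-5-methyl-3-[(1E)-penta-1,4-dien-1-yl]furan-2(5H)-one
Conditions: Pd(PPh3)4 (5 mol%), CuI (10 mol%), CsF, DMF, 40 °C; product used at once
Reagents that add atoms: none
Why: Stille coupling promoted by CuI and fluoride joins the α-stannyl butenolide and the vinyl iodide with retention of both alkene geometries and creates the 2-carbonyl-activated E diene under neutral conditions that leave the skipped dienes in place.

Step 10
Reactants: 19 (5R)-5-[(1R,3E)-1-[(2S,6S)-1-acetyl-6-methylpiperidin-2-yl]hepta-3,6-dien-1-yl]-5-methyl-3-[(1E)-penta-1,4-dien-1-yl]furan-2(5H)-one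
Product: 21 6,7-didehydro-8a-deoxy target (ring A closed as the C6=C7 cyclohexene; A/B trans-fused), via Diels–Alder adduct 20 (not isolated)
Conditions: PhMe (2 mM), BHT (cat.), 110 °C; then second-generation Ru benzylidene catalyst (G-II, 5 mol%), 60 °C, Ar sparge
Reagents that add atoms: none
Why: Heating lets the electron-poor 2-carbonyl diene C3a=C9a–C9=C8a add the tethered E alkene C4=C4a in a concerted intramolecular Diels–Alder reaction (three-atom tether C3–C2'–C1'), after which Ru-carbene exchange between the two allyl arms expels ethene; the closest known types are nonatriene intramolecular Diels–Alder reactions of 2-acyl dienes and metathesis of trans-1,2-diallylcyclohexanes. Ring B closes by the [4+2] event (bonds C3a–C4 and C8a–C4a), ring C closes as the five-membered tether ring of the same cycloaddition, and ring A closes last by six-membered ring-closing metathesis (C6=C7). C3a is fixed because the tether from the quaternary C3 can reach only the butenolide face that carries C2'; C4 follows from the syn (endo) tether orientation that gives the cis-fused hydrindene; C4a follows from the E geometry of the dienophile (H4 and H4a trans); C8a follows from the E diene and is re-set in step 12. The step needs the syn-tether transition state over the anti one: the anti mode would lead to a trans-fused cyclopentane on a cis-bicyclo[3.3.0] lactone, which is strongly strained, and would push the C2' piperidinyl group over the lactone, whereas in the syn mode that group is pseudo-equatorial. Chemoselectivity is secured by the order of events: the thermal cycloaddition is complete before the catalyst is added, so metathesis meets only the two terminal alkenes, and the trans-diallyl array closes to a strain-free trans-fused cyclohexene.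

Step 11
Reactants: 21 6,7-didehydro-8a-deoxy target
Product: 22 8a-deoxy target (C8a–H in place of C8a–OH; A/B trans-fused)
Conditions: H2 (1 atm), RhCl(PPh3)3 (5 mol%), PhH/EtOH, rt
Reagents that add atoms: none
Why: Homogeneous hydrogenation with RhCl(PPh3)3 saturates the unhindered cis-disubstituted C6=C7 alkene and leaves the trisubstituted, conjugated and hindered C9=C9a alkene untouched; no stereocentre is formed.

Step 12
Reactants: 22 8a-deoxy target
Product: 25 target CNP0529632.1 (8a-OH trans to H4a), via potassium dienolate 23 (not isolated), via hydroperoxide 24 (not isolated)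
Conditions: KHMDS, THF, −78 °C; then O2, P(OEt)3, −78 to −20 °C; AcOH quench
Reagents that add atoms: dioxygen O=O
Why: Vinylogous enolate oxygenation: the silazide removes the axial C8a–H (γ to the lactone carbonyl; the acetamide is too weakly acidic to compete) and O2 is captured at the γ-terminus by axial attack on the convex face opposite ring C, as in the trapping of 9-decalyl intermediates, which gives the trans-fused 8a-hydroperoxide that the phosphite reduces in situ to the tertiary alcohol with the conjugated C9=C9a alkene restored.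

**Compound list**

1 | (S)-2-methylpiperidine | C[C@H]1CCCCN1 | starting material
2 | 1-[(2S)-2-methylpiperidin-1-yl]ethan-1-one | CC(=O)N1[C@@H](C)CCCC1 | intermediate
3 | 1-[(6S)-2-methoxy-6-methylpiperidin-1-yl]ethan-1-one (C2 epimers) | CC(=O)N1[C@@H](C)CCCC1OC | intermediate
4 | hexa-1,5-dien-3-ol (racemic) | C=CCC(O)C=C | starting material
5 | 2-methoxypropene | COC(C)=C | starting material
6 | 3-(prop-1-en-2-yloxy)hexa-1,5-diene (allyl isopropenyl ether) | C=CCC(OC(C)=C)C=C | intermediate
7 | (5E)-nona-5,8-dien-2-one | CC(=O)CC/C=C/CC=C | intermediate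
8 | trimethyl{[(2Z,5E)-nona-2,5,8-trien-2-yl]oxy}silane | C/C(O[Si](C)(C)C)=C/C/C=C/CC=C | intermediate
9 | (2S)-1-acetyl-2-methyl-2,3,4,5-tetrahydropyridin-1-ium triflate | CC(=O)[N+]1=CCCC[C@@H]1C.[O-]S(=O)(=O)C(F)(F)F | intermediate
10 | (3R,5E)-3-[(2S,6S)-1-acetyl-6-methylpiperidin-2-yl]nona-5,8-dien-2-one | CC(=O)N1[C@@H](C)CCC[C@H]1[C@@H](C/C=C/CC=C)C(C)=O | intermediate
11 | ethyl propiolate | C#CC(=O)OCC | starting material
12 | lithium ethyl propiolate | [Li]C#CC(=O)OCC | intermediate
13 | ethyl (4S,5R,7E)-5-[(2S,6S)-1-acetyl-6-methylpiperidin-2-yl]-4-hydroxy-4-methylundeca-7,10-dien-2-ynoate | CC(=O)N1[C@@H](C)CCC[C@H]1[C@@H](C/C=C/CC=C)[C@](C)(O)C#CC(=O)OCC | intermediate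
14 | ethyl (2E,4S,5R,7E)-5-[(2S,6S)-1-acetyl-6-methylpiperidin-2-yl]-4-hydroxy-4-methyl-2-(tributylstannyl)undeca-2,7,10-trienoate | CC(=O)N1[C@@H](C)CCC[C@H]1[C@@H](C/C=C/CC=C)[C@](C)(O)/C=C(/[Sn](CCCC)(CCCC)CCCC)C(=O)OCC | intermediate
15 | (5S)-5-[(1R,3E)-1-[(2S,6S)-1-acetyl-6-methylpiperidin-2-yl]hepta-3,6-dien-1-yl]-5-methyl-3-(tributylstannyl)furan-2(5H)-one | CC(=O)N1[C@@H](C)CCC[C@H]1[C@@H](C/C=C/CC=C)[C@]1(C)OC(=O)C(=C1)[Sn](CCCC)(CCCC)CCCC | intermediate
16 | pent-1-en-4-yne | C=CCC#C | starting material
17 | diisobutyl[(1E)-penta-1,4-dien-1-yl]alane | CC(C)C[Al](CC(C)C)/C=C/CC=C | intermediate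
18 | (1E)-1-iodopenta-1,4-diene | I/C=C/CC=C | intermediate
19 | (5R)-5-[(1R,3E)-1-[(2S,6S)-1-acetyl-6-methylpiperidin-2-yl]hepta-3,6-dien-1-yl]-5-methyl-3-[(1E)-penta-1,4-dien-1-yl]furan-2(5H)-one | CC(=O)N1[C@@H](C)CCC[C@H]1[C@@H](C/C=C/CC=C)[C@]1(C)OC(=O)C(/C=C/CC=C)=C1 | intermediate
20 | Diels–Alder adduct: rings B, C and D closed; allyl groups on C4a and C8a (trans); H3a, H4 and H8a on one face, H4a on the other | CC(=O)N1[C@@H](C)CCC[C@H]1[C@H]1C[C@@H]2[C@H]3C(=C[C@H](CC=C)[C@H]2CC=C)C(=O)O[C@@]13C | intermediate
21 | 6,7-didehydro-8a-deoxy target (ring A as C6=C7 cyclohexene; A/B trans-fused) | CC(=O)N1[C@@H](C)CCC[C@H]1[C@H]1C[C@@H]2[C@H]3C(=C[C@@H]4CC=CC[C@@H]24)C(=O)O[C@@]13C | intermediate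
22 | 8a-deoxy target (C8a–H on the face that later carries OH) | CC(=O)N1[C@@H](C)CCC[C@H]1[C@H]1C[C@@H]2[C@H]3C(=C[C@@H]4CCCC[C@@H]24)C(=O)O[C@@]13C | intermediate
23 | potassium dienolate of 22 (C1(O–)=C9a–C9=C8a) | CC(=O)N1[C@@H](C)CCC[C@H]1[C@H]1C[C@@H]2[C@H]3C(C=C4CCCC[C@@H]24)=C([O-])O[C@@]13C.[K+] | intermediate
24 | 8a-hydroperoxide (OOH in place of the target OH) | CC(=O)N1[C@@H](C)CCC[C@H]1[C@H]1C[C@@H]2[C@H]3C(=C[C@]4(OO)CCCC[C@@H]24)C(=O)O[C@@]13C | intermediate
25 | CNP0529632.1: (3R,3aS,4S,4aS,8aS,2'R) lactone with (2S,6S)-1-acetyl-6-methylpiperidin-2-yl on C2' | CC(=O)N1[C@@H](C)CCC[C@H]1[C@H]1C[C@@H]2[C@H]3C(=C[C@]4(O)CCCC[C@@H]24)C(=O)O[C@@]13C | target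

**Step count.** Total: 12 steps. Longest linear sequence: 9 steps (steps 1, 2, 5, 6, 7, 9, 10, 11, 12; the branch through steps 3 and 4 is equally long).

**Steps most likely to fail**

1. Step 10. What may go wrong: the anti (exo) orientation of the C3–C2'–C1' tether competes with the required syn one, which would invert C4 and C4a relative to C3; or bimolecular Diels–Alder dimerisation of the diene outruns cyclisation. Fallback, setting out from 19 and coming back at 21: the order of the two ring-forming events is reversed. Z-selective ring-closing metathesis of the two terminal alkenes at room temperature (cyclometalated Z-selective Ru catalyst, 1 mM) should give the 13-membered macrocyclic tetraene butenolide F1. Heating F1 (PhMe, 110–150 °C) should then bring about a transannular Diels–Alder reaction. The E dienophile is now held at both ends, so the short three-atom bridge is expected to take the endo position and the four-carbon bridge the exo position, which gives 21.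

2. Step 12. What may go wrong: oxygenation at the α-carbon C9a instead of the γ-carbon C8a, oxygen delivery to the concave face, or further oxidation at the hydroperoxide stage. Fallback, setting out from 22 and coming back at 25: deconjugation, epoxidation and elimination. Kinetic α-protonation of the dienolate (KHMDS, then AcOH at −78 °C) should give the β,γ-unsaturated lactone F2. mCPBA should epoxidise its electron-rich C8a=C9 alkene from the convex face to give the 8a,9-epoxide F3. DBU then removes H9a and opens the epoxide (E1cB) to 25, with the oxygen position fixed by the epoxide.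

3. Step 5. What may go wrong: poor discrimination between the two faces of the prochiral enol silane (C2' epimers), and C–C bond formation through the terminal enol silane regioisomer. Fallback, setting out from 4 and 3 and coming back at 10: ester enolate chemistry replaces the ketone enol silane. Orthoester Claisen rearrangement of 4 with trimethyl orthoacetate (cat. propionic acid, 140 °C) should give methyl (4E)-octa-4,7-dienoate F4, which can enolise at one carbon only. LDA and TMSCl (THF, or THF/DMPU for the other geometry) should give the silyl ketene acetal F5 of defined geometry. TMSOTf-catalysed addition of F5 to 3 should give the ester F6, with the ketene acetal geometry as the handle on the C2' configuration. MeNH(OMe)·HCl with i-PrMgCl should convert F6 into the N-methoxy-N-methylamide F7, and MeMgBr should then give 10.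

**Further compounds**

F1 | step 10 | 13-membered macrocyclic tetraene butenolide (carbocycle C3–C2'–C1'–C4=C4a–C5–C6=C7–C8–C8a=C9–C9a=C3a; C4=C4a E, C6=C7 Z, C8a=C9 E) | CC(=O)N1[C@@H](C)CCC[C@H]1[C@H]1C/C=C/C/C=C\C/C=C/C2=C[C@@]1(C)OC2=O
F2 | step 12 | β,γ-unsaturated lactone (C8a=C9 alkene, H on C9a; C9a epimers) | CC(=O)N1[C@@H](C)CCC[C@H]1[C@H]1C[C@@H]2[C@H]3C(C=C4CCCC[C@@H]24)C(=O)O[C@@]13C
F3 | step 12 | 8a,9-epoxide (oxygen on the face of H4; C9a epimers) | CC(=O)N1[C@@H](C)CCC[C@H]1[C@H]1C[C@@H]2[C@H]3C([C@H]5O[C@]54CCCC[C@@H]24)C(=O)O[C@@]13C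
F4 | step 5 | methyl (4E)-octa-4,7-dienoate | COC(=O)CC/C=C/CC=C
F5 | step 5 | {[(1E,4E)-1-methoxyocta-1,4,7-trien-1-yl]oxy}trimethylsilane | C[Si](C)(C)O/C(OC)=C/C/C=C/CC=C
F6 | step 5 | methyl (2R,4E)-2-[(2S,6S)-1-acetyl-6-methylpiperidin-2-yl]octa-4,7-dienoate | CC(=O)N1[C@@H](C)CCC[C@H]1[C@@H](C/C=C/CC=C)C(=O)OC
F7 | step 5 | (2R,4E)-2-[(2S,6S)-1-acetyl-6-methylpiperidin-2-yl]-N-methoxy-N-methylocta-4,7-dienamide | CC(=O)N1[C@@H](C)CCC[C@H]1[C@@H](C/C=C/CC=C)C(=O)N(C)OC
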